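Benzofuran numbering is used throughout: O1, C2 (bears syringyl ring A), C3 (bears CH2OH), benzo ring B = C3a–C7a. The retrosynthesis first places a disposable OH on C4, then cuts ring B at C6–C7, C4–C5 and C3a–C4.
Enabling feature: in ring B the methoxy-bearing C7 is bonded to C7a. C7a (attached to O1) and C3a are the two carbons of an enol ether of the heterocycle. C7 is therefore the carbene carbon of a methoxy(4,5-dihydrofuran-2-yl)carbene chromium complex, C5 (side chain) and C6 (H) are a terminal alkyne, and C4 is a CO ligand.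
Forward order: the O1–C2–C3–C3a–C7a ring is made first (aldol, alkene cleavage to a lactol, dehydration). It is metalated at the future C7a and converted into the carbene complex. Ring B closes last, with silylated (E)-pent-2-en-4-yn-1-ol delivering the finished side chain.
Stereochemistry: C2 and C3 both come from one Evans syn aldol controlled by (R)-4-benzyloxazolidin-2-one (syn aldol = trans ring). The E alkene is bought with the enynol.
End game: the C4 hydroxyl leaves through its triflate (palladium/formate), then fluoride removes the three silyl groups.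

Key step: step 10

Abbreviations: TBS = tert-butyldimethylsilyl; Ar = 4-(tert-butyldimethylsilyloxy)-3,5-dimethoxyphenyl.
Assumption: commercial pent-2-en-4-yn-1-ol is used as the pure E isomer (fractionated first if supplied as a mixture).

Step 1
Reactants: 1 syringaldehyde
Product: 2 4-(tert-butyldimethylsilyloxy)-3,5-dimethoxybenzaldehyde
Conditions: TBSCl, imidazole, DMF, rt
Reagents that add atoms: tert-butyldimethylsilyl chloride, CC(C)(C)[Si](C)(C)Cl
Why: Imidazole-promoted O-silylation of a phenol leaves the aldehyde untouched and removes the acidic proton that would quench the later enolate and organolithium steps.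

Step 2
Reactants: 3 (R)-4-benzyloxazolidin-2-one; 4 pent-4-enoyl chloride
Product: 5 (R)-4-benzyl-3-(pent-4-enoyl)oxazolidin-2-one
Conditions: Et3N, DMAP (cat.), CH2Cl2, 0 °C → rt
Reagents that add atoms: none
Why: N-acylation of an Evans oxazolidinone with an acid chloride under nucleophilic catalysis is routine and does not touch the stereocentre of the auxiliary.

Step 3
Reactants: 5 (R)-4-benzyl-3-(pent-4-enoyl)oxazolidin-2-one; 2 4-(tert-butyldimethylsilyloxy)-3,5-dimethoxybenzaldehyde
Product: 8 (R)-4-benzyl-3-[(2R)-2-{(R)-Ar(hydroxy)methyl}pent-4-enoyl]oxazolidin-2-one (syn aldol), via Z boron enolate 6 (not isolated), via boron aldolate 7 (not isolated)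
Conditions: Bu2BOTf, Et3N, CH2Cl2, −78 → 0 °C; 2, −78 → 0 °C; H2O2, MeOH, pH 7 buffer, 0 °C
Reagents that add atoms: dibutylboron triflate, CCCCB(CCCC)OS(=O)(=O)C(F)(F)F (its Bu2B group is found only in 6 and 7, not in 8)
Why: In this Evans syn aldol reaction the Z enolate 6 reacts through a closed Zimmerman–Traxler chair in which the benzyl group of the (R)-auxiliary blocks one enolate face, so the auxiliary sets both new centres (α-carbon R and carbinol R, the syn pair that becomes trans C3/C2).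

Step 4
Reactants: 8 syn aldol
Product: 9 (1R,2S)-1-Ar-2-(prop-2-enyl)propane-1,3-diol
Conditions: LiBH4, MeOH (1 equiv), THF, 0 °C
Reagents that add atoms: none
Why: Reductive removal of the Evans auxiliary with LiBH4 turns the exocyclic imide carbonyl into the CH2OH group of C3 without epimerisation, and the silyl ether and terminal alkene are inert to borohydride.

Step 5
Reactants: 9 (1R,2S)-1-Ar-2-(prop-2-enyl)propane-1,3-diol
Product: 10 (1R,2S)-1-Ar-2-[(tert-butyldimethylsilyloxy)methyl]pent-4-en-1-ol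
Conditions: TBSCl (1.05 equiv), imidazole, CH2Cl2, 0 °C
Reagents that add atoms: tert-butyldimethylsilyl chloride, CC(C)(C)[Si](C)(C)Cl
Why: This chemoselective silylation works because the unhindered primary hydroxyl reacts far faster than the secondary benzylic one, which must stay free to become O1.

Step 6
Reactants: 10 (1R,2S)-1-Ar-2-[(tert-butyldimethylsilyloxy)methyl]pent-4-en-1-ol
Product: 13 (4S,5R)-5-Ar-4-[(tert-butyldimethylsilyloxy)methyl]tetrahydrofuran-2-ol (both anomers), via triol 11 (not isolated), via hydroxy aldehyde 12 (not isolated)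
Conditions: OsO4 (2 mol %), NaIO4, 2,6-lutidine, dioxane–H2O, rt
Reagents that add atoms: OsO4, O=[Os](=O)(=O)=O (catalytic carrier of the oxygen atoms); NaIO4, [Na+].[O-]I(=O)(=O)=O (stoichiometric oxygen source)
Why: Lemieux–Johnson oxidative cleavage is preferred to ozone because it spares the electron-rich ring A, and the γ-hydroxy aldehyde 12 closes by itself (5-exo-trig hemiacetal formation) to the lactol.

Step 7
Reactants: 13 lactol
Product: 15 (2R,3S)-2-Ar-3-[(tert-butyldimethylsilyloxy)methyl]-2,3-dihydrofuran, via anomeric mesylate 14 (not isolated)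
Conditions: MsCl, Et3N (excess), CH2Cl2, −40 °C → reflux; Et3N-deactivated silica
Reagents that add atoms: methanesulfonyl chloride, CS(=O)(=O)Cl (its mesyl group is found only in 14, not in 15)
Why: Anomeric mesylation followed by amine-induced elimination is the usual lactol-to-cyclic-enol-ether (glycal-type) dehydration, only one neighbouring carbon bears hydrogens so a single alkene can form, and the basic medium protects the acid-labile product.

Step 8
Reactants: 15 (2R,3S)-2-Ar-3-[(tert-butyldimethylsilyloxy)methyl]-2,3-dihydrofuran; 16 chromium hexacarbonyl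
Product: 19 pentacarbonyl{methoxy[(4S,5R)-5-Ar-4-{(tert-butyldimethylsilyloxy)methyl}-4,5-dihydrofuran-2-yl]carbene}chromium, via vinyllithium 17 (not isolated), via lithium acylchromate 18 (not isolated)
Conditions: t-BuLi (1.2 equiv), THF, −78 → 0 °C; Cr(CO)6, Et2O, 0 °C → rt; evaporate; Me3OBF4, CH2Cl2, 0 °C → rt; chromatography under N2 without amine
Reagents that add atoms: trimethyloxonium tetrafluoroborate, C[O+](C)C.F[B-](F)(F)F (O-methyl group); tert-butyllithium, [Li]C(C)(C)C (lithium of 17 and 18 only)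
Why: In this Fischer carbene synthesis t-BuLi removes the oxygen-activated sp2 hydrogen of the cyclic enol ether (kinetic α-alkoxyvinyl lithiation), the vinyllithium adds to a CO ligand of Cr(CO)6, and O-methylation of the acylchromate gives the methoxycarbene with both stereocentres untouched.

Step 9
Reactants: 20 (E)-pent-2-en-4-yn-1-ol
Product: 21 (E)-tert-butyldimethyl(pent-2-en-4-ynyloxy)silane
Conditions: TBSCl, imidazole, CH2Cl2, 0 °C → rt
Reagents that add atoms: tert-butyldimethylsilyl chloride, CC(C)(C)[Si](C)(C)Cl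
Why: Standard silylation of a primary allylic alcohol affects neither the terminal alkyne nor the alkene geometry.

Step 10
Reactants: 19 chromium carbene complex; 21 (E)-tert-butyldimethyl(pent-2-en-4-ynyloxy)silane
Product: 24 (2R,3S)-2-Ar-3-[(tert-butyldimethylsilyloxy)methyl]-5-[(E)-3-(tert-butyldimethylsilyloxy)prop-1-enyl]-7-methoxy-2,3-dihydrobenzofuran-4-ol, via vinylketene complex 22 (not isolated), via arene tricarbonylchromium complex 23 (not isolated)
Conditions: 21 (1.5–2 equiv), THF (0.05 M, degassed), 50 °C; then air, Et2O, rt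
Reagents that add atoms: none
Why: Dötz benzannulation: warming expels one CO ligand from 19, the alkyne of 21 binds and inserts into the Cr=C bond (C6–C7), and a CO ligand migrates to the new carbene carbon (C4–C5) to give the dienylketene complex 22. Ring B closes by a six-electron electrocyclisation of 22 that joins the ketene carbon C4 to C3a, the β-carbon of the enol ether, and the hydrogen on C3a then moves to oxygen to give the phenol complex 23, from which air removes the Cr(CO)3 unit. The closest known reactions are the benzannulations of methoxy(dihydropyranyl)- and methoxy(dihydrofuranyl)carbene chromium complexes with terminal alkynes, and conjugated enynes are known to take part through the triple bond only. No stereocentre is formed, and C2 and C3 pass through unchanged because the medium is neutral and the vinylogously acidic hydrogen at the future C3 of 19 never meets a base. The step needs the side chain at C5 beside the CO-derived C4 and hydrogen at C6 beside C7, which is the normal steric outcome for a terminal alkyne, since in the vinylcarbene intermediate the carbon next to the old carbene carbon lies against a CO ligand and tolerates only hydrogen.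

Step 11
Reactants: 24 C4 phenol
Product: 25 (2R,3S)-2-Ar-3-[(tert-butyldimethylsilyloxy)methyl]-5-[(E)-3-(tert-butyldimethylsilyloxy)prop-1-enyl]-7-methoxy-2,3-dihydrobenzofuran-4-yl trifluoromethanesulfonate
Conditions: Tf2O, pyridine, CH2Cl2, −78 → 0 °C
Reagents that add atoms: trifluoromethanesulfonic anhydride, O=S(=O)(OS(=O)(=O)C(F)(F)F)C(F)(F)F
Why: O-sulfonylation of a phenol with Tf2O and pyridine works even for flanked phenols, the silyl ethers and alkene tolerate the cold buffered medium, and capping the oxygen ends the lability of the ortho-hydroxycinnamyl ether.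

Step 12
Reactants: 25 C4 triflate
Product: 26 (2R,3S)-2-Ar-3-[(tert-butyldimethylsilyloxy)methyl]-5-[(E)-3-(tert-butyldimethylsilyloxy)prop-1-enyl]-7-methoxy-2,3-dihydrobenzofuran
Conditions: Pd(OAc)2 (5 mol %), 1,1'-bis(diphenylphosphino)ferrocene (10 mol %), HCO2H, Et3N, DMF, 70 °C
Reagents that add atoms: none
Why: In this palladium-catalysed formate hydrogenolysis of an aryl triflate, zerovalent palladium formed in situ inserts into the C4–O bond, formate displaces triflate and loses CO2, and reductive elimination gives C4–H, while the allylic silyl ether is too poor a leaving group to ionise.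

Step 13
Reactants: 26 tris-TBS ether
Product: 27 4-[(2R,3S)-3-(hydroxymethyl)-5-[(E)-3-hydroxyprop-1-enyl]-7-methoxy-2,3-dihydrobenzofuran-2-yl]-2,6-dimethoxyphenol (target)
Conditions: Bu4NF (4 equiv), AcOH (4 equiv), THF, 0 °C → rt
Reagents that add atoms: none
Why: Fluoride-induced Si–O cleavage removes the aryl and both primary TBS ethers in one operation, and the AcOH buffer keeps the ring A phenol protonated so that O1 is not expelled through a quinone methide and C2 keeps its configuration.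

Compound list
1 | syringaldehyde | COc1cc(C=O)cc(OC)c1O | starting material
2 | 4-(tert-butyldimethylsilyloxy)-3,5-dimethoxybenzaldehyde | COc1cc(C=O)cc(OC)c1O[Si](C)(C)C(C)(C)C | intermediate
3 | (R)-4-benzyloxazolidin-2-one | O=C1N[C@H](Cc2ccccc2)CO1 | starting material
4 | pent-4-enoyl chloride | C=CCCC(=O)Cl | starting material
5 | (R)-4-benzyl-3-(pent-4-enoyl)oxazolidin-2-one | C=CCCC(=O)N1[C@H](Cc2ccccc2)COC1=O | intermediate
6 | Z dibutylboron enolate of 5 | C=CC/C=C(\OB(CCCC)CCCC)N1[C@H](Cc2ccccc2)COC1=O | intermediate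
7 | dibutylboron aldolate of 8 | C=CC[C@H]([C@@H](OB(CCCC)CCCC)c1cc(OC)c(O[Si](C)(C)C(C)(C)C)c(OC)c1)C(=O)N1[C@H](Cc2ccccc2)COC1=O | intermediate
8 | (R)-4-benzyl-3-[(2R)-2-{(R)-Ar(hydroxy)methyl}pent-4-enoyl]oxazolidin-2-one | C=CC[C@H]([C@@H](O)c1cc(OC)c(O[Si](C)(C)C(C)(C)C)c(OC)c1)C(=O)N1[C@H](Cc2ccccc2)COC1=O | intermediate
9 | (1R,2S)-1-Ar-2-(prop-2-enyl)propane-1,3-diol | C=CC[C@H]([C@@H](O)c1cc(OC)c(O[Si](C)(C)C(C)(C)C)c(OC)c1)CO | intermediate
10 | (1R,2S)-1-Ar-2-[(tert-butyldimethylsilyloxy)methyl]pent-4-en-1-ol | C=CC[C@H]([C@@H](O)c1cc(OC)c(O[Si](C)(C)C(C)(C)C)c(OC)c1)CO[Si](C)(C)C(C)(C)C | intermediate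
11 | (4S,5R)-5-Ar-4-[(tert-butyldimethylsilyloxy)methyl]pentane-1,2,5-triol (both C2 epimers) | OCC(O)C[C@H]([C@@H](O)c1cc(OC)c(O[Si](C)(C)C(C)(C)C)c(OC)c1)CO[Si](C)(C)C(C)(C)C | intermediate
12 | (3S,4R)-4-Ar-3-[(tert-butyldimethylsilyloxy)methyl]-4-hydroxybutanal | O=CC[C@H]([C@@H](O)c1cc(OC)c(O[Si](C)(C)C(C)(C)C)c(OC)c1)CO[Si](C)(C)C(C)(C)C | intermediate
13 | (4S,5R)-5-Ar-4-[(tert-butyldimethylsilyloxy)methyl]tetrahydrofuran-2-ol (both anomers) | COc1cc([C@@H]2OC(O)C[C@H]2CO[Si](C)(C)C(C)(C)C)cc(OC)c1O[Si](C)(C)C(C)(C)C | intermediate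
14 | (4S,5R)-5-Ar-4-[(tert-butyldimethylsilyloxy)methyl]tetrahydrofuran-2-yl methanesulfonate (both anomers) | COc1cc([C@@H]2OC(OS(C)(=O)=O)C[C@H]2CO[Si](C)(C)C(C)(C)C)cc(OC)c1O[Si](C)(C)C(C)(C)C | intermediate
15 | (2R,3S)-2-Ar-3-[(tert-butyldimethylsilyloxy)methyl]-2,3-dihydrofuran | COc1cc([C@@H]2OC=C[C@H]2CO[Si](C)(C)C(C)(C)C)cc(OC)c1O[Si](C)(C)C(C)(C)C | intermediate
16 | chromium hexacarbonyl | [Cr].[C-]#[O+].[C-]#[O+].[C-]#[O+].[C-]#[O+].[C-]#[O+].[C-]#[O+] | starting material
17 | [(4S,5R)-5-Ar-4-{(tert-butyldimethylsilyloxy)methyl}-4,5-dihydrofuran-2-yl]lithium | COc1cc([C@@H]2OC([Li])=C[C@H]2CO[Si](C)(C)C(C)(C)C)cc(OC)c1O[Si](C)(C)C(C)(C)C | intermediate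
18 | lithium pentacarbonyl[(4S,5R)-5-Ar-4-{(tert-butyldimethylsilyloxy)methyl}-4,5-dihydrofuran-2-carbonyl]chromate | [Li+].COc1cc([C@@H]2OC(C([O-])=[Cr](=C=O)(=C=O)(=C=O)(=C=O)=C=O)=C[C@H]2CO[Si](C)(C)C(C)(C)C)cc(OC)c1O[Si](C)(C)C(C)(C)C | intermediate
19 | pentacarbonyl{methoxy[(4S,5R)-5-Ar-4-{(tert-butyldimethylsilyloxy)methyl}-4,5-dihydrofuran-2-yl]carbene}chromium | COc1cc([C@@H]2OC(C(OC)=[Cr](=C=O)(=C=O)(=C=O)(=C=O)=C=O)=C[C@H]2CO[Si](C)(C)C(C)(C)C)cc(OC)c1O[Si](C)(C)C(C)(C)C | intermediate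
20 | (E)-pent-2-en-4-yn-1-ol | C#C/C=C/CO | starting material
21 | (E)-tert-butyldimethyl(pent-2-en-4-ynyloxy)silane | C#C/C=C/CO[Si](C)(C)C(C)(C)C | intermediate
22 | tricarbonylchromium complex of the dienylketene (ketene carbon = C4, ketene α-carbon = C5 with the side chain, then C6H=C7(OMe) attached to the dihydrofuran) | COc1cc([C@@H]2OC(/C(OC)=C\C(=C=O)/C=C/CO[Si](C)(C)C(C)(C)C)=C[C@H]2CO[Si](C)(C)C(C)(C)C)cc(OC)c1O[Si](C)(C)C(C)(C)C.[Cr].[C-]#[O+].[C-]#[O+].[C-]#[O+] | intermediate
23 | tricarbonyl(η6-ring B)chromium complex of phenol 24 | COc1cc([C@@H]2Oc3c(OC)cc(/C=C/CO[Si](C)(C)C(C)(C)C)c(O)c3[C@H]2CO[Si](C)(C)C(C)(C)C)cc(OC)c1O[Si](C)(C)C(C)(C)C.[Cr].[C-]#[O+].[C-]#[O+].[C-]#[O+] | intermediate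
24 | (2R,3S)-2-Ar-3-[(tert-butyldimethylsilyloxy)methyl]-5-[(E)-3-(tert-butyldimethylsilyloxy)prop-1-enyl]-7-methoxy-2,3-dihydrobenzofuran-4-ol | COc1cc([C@@H]2Oc3c(OC)cc(/C=C/CO[Si](C)(C)C(C)(C)C)c(O)c3[C@H]2CO[Si](C)(C)C(C)(C)C)cc(OC)c1O[Si](C)(C)C(C)(C)C | intermediate
25 | C4 trifluoromethanesulfonate of 24 | COc1cc([C@@H]2Oc3c(OC)cc(/C=C/CO[Si](C)(C)C(C)(C)C)c(OS(=O)(=O)C(F)(F)F)c3[C@H]2CO[Si](C)(C)C(C)(C)C)cc(OC)c1O[Si](C)(C)C(C)(C)C | intermediate
26 | (2R,3S)-2-Ar-3-[(tert-butyldimethylsilyloxy)methyl]-5-[(E)-3-(tert-butyldimethylsilyloxy)prop-1-enyl]-7-methoxy-2,3-dihydrobenzofuran | COc1cc([C@@H]2Oc3c(OC)cc(/C=C/CO[Si](C)(C)C(C)(C)C)cc3[C@H]2CO[Si](C)(C)C(C)(C)C)cc(OC)c1O[Si](C)(C)C(C)(C)C | intermediate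
27 | 4-[(2R,3S)-3-(hydroxymethyl)-5-[(E)-3-hydroxyprop-1-enyl]-7-methoxy-2,3-dihydrobenzofuran-2-yl]-2,6-dimethoxyphenol | COc1cc([C@@H]2Oc3c(OC)cc(/C=C/CO)cc3[C@H]2CO)cc(OC)c1O | target

Total step count: 13. Longest linear sequence: 11 (steps 1, 3–8, 10–13).

Steps most likely to fail

Step 8. Deprotonation may not stay at the enol ether hydrogen. The ring A positions flanked by a methoxy group and the benzylic carbon, or the benzylic C–H next to oxygen, may be metalated in competition. The sensitive enol ether may also degrade during the sequence. The fallback replaces C–H lithiation by tin–lithium exchange at a predefined carbon and sets out from lactol 13.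
- PhSO2H and CaCl2 in CH2Cl2 convert 13 into the anomeric phenyl sulfone F1.
- The acidic hydrogen next to sulfur is removed with n-BuLi in THF at −78 °C, and the anion is quenched with Bu3SnCl to give the α-stannyl sulfone F2.
- Heating with i-Pr2NEt in CHCl3 makes F2 lose benzenesulfinic acid and gives the 5-tributylstannyl-2,3-dihydrofuran F3.
- n-BuLi in THF at −78 °C exchanges tin for lithium at that carbon only and delivers vinyllithium 17, where the route is rejoined.

Step 10. The conjugated enyne may oligomerise on chromium or engage its alkene. The ortho-hydroxycinnamyl silyl ether that forms may lose silanol or be over-oxidised during demetalation. The fallback keeps the same ring closure but builds the side chain afterwards, and it sets out from complex 19.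
- Heating 19 with commercial 3,3-diethoxyprop-1-yne in THF, followed by airing, gives the 5-(diethoxymethyl) C4 phenol F4.
- Pyridinium tosylate in wet acetone hydrolyses it to the salicylaldehyde F5.
- Tf2O and pyridine give the formyl triflate F6, whose C4–O bond is activated by the ortho aldehyde.
- Pd(OAc)2, 1,1'-bis(diphenylphosphino)ferrocene, HCO2H and Et3N in DMF reduce it to the 5-carbaldehyde F7.
- Horner–Wadsworth–Emmons olefination with triethyl phosphonoacetate (LiCl, DBU, MeCN) gives the E enoate F8.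
- i-Bu2AlH in CH2Cl2 at −78 °C gives the allylic alcohol F9.
- Bu4NF/AcOH removes the two remaining silyl groups, and the route is rejoined at target 27.

Step 12. Oxidative addition at the doubly flanked, electron-rich C4–O bond may be slow. The palladium hydride generated from formate may then saturate or shift the styrenyl double bond, or the triflate may be hydrolysed back to the phenol. The fallback avoids hydride altogether by forming a carbon–tin bond and cleaving it by protonolysis. It sets out from triflate 25.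
- Coupling with Me3SnSnMe3 (Pd(PPh3)4, LiCl, dioxane, 90 °C) gives the C4 trimethylstannane F10.
- C4 lies para to the C7 methoxy group, so ipso protonation with AcOH in CH2Cl2 at rt should cleave the C–Sn bond and return the route at 26.

Further compounds
F1 | step 8 | (4S,5R)-5-Ar-4-[(tert-butyldimethylsilyloxy)methyl]-2-(phenylsulfonyl)tetrahydrofuran (both anomers) | COc1cc([C@@H]2OC(S(=O)(=O)c3ccccc3)C[C@H]2CO[Si](C)(C)C(C)(C)C)cc(OC)c1O[Si](C)(C)C(C)(C)C
F2 | step 8 | (4S,5R)-5-Ar-4-[(tert-butyldimethylsilyloxy)methyl]-2-(phenylsulfonyl)-2-(tributylstannyl)tetrahydrofuran (C2 epimers) | COc1cc([C@@H]2OC([Sn](CCCC)(CCCC)CCCC)(S(=O)(=O)c3ccccc3)C[C@H]2CO[Si](C)(C)C(C)(C)C)cc(OC)c1O[Si](C)(C)C(C)(C)C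
F3 | step 8 | (2R,3S)-2-Ar-3-[(tert-butyldimethylsilyloxy)methyl]-5-(tributylstannyl)-2,3-dihydrofuran | COc1cc([C@@H]2OC([Sn](CCCC)(CCCC)CCCC)=C[C@H]2CO[Si](C)(C)C(C)(C)C)cc(OC)c1O[Si](C)(C)C(C)(C)C
F4 | step 10 | (2R,3S)-2-Ar-3-[(tert-butyldimethylsilyloxy)methyl]-5-(diethoxymethyl)-7-methoxy-2,3-dihydrobenzofuran-4-ol | COc1cc([C@@H]2Oc3c(OC)cc(C(OCC)OCC)c(O)c3[C@H]2CO[Si](C)(C)C(C)(C)C)cc(OC)c1O[Si](C)(C)C(C)(C)C
F5 | step 10 | (2R,3S)-2-Ar-3-[(tert-butyldimethylsilyloxy)methyl]-4-hydroxy-7-methoxy-2,3-dihydrobenzofuran-5-carbaldehyde | COc1cc([C@@H]2Oc3c(OC)cc(C=O)c(O)c3[C@H]2CO[Si](C)(C)C(C)(C)C)cc(OC)c1O[Si](C)(C)C(C)(C)C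
F6 | step 10 | (2R,3S)-2-Ar-3-[(tert-butyldimethylsilyloxy)methyl]-5-formyl-7-methoxy-2,3-dihydrobenzofuran-4-yl trifluoromethanesulfonate | COc1cc([C@@H]2Oc3c(OC)cc(C=O)c(OS(=O)(=O)C(F)(F)F)c3[C@H]2CO[Si](C)(C)C(C)(C)C)cc(OC)c1O[Si](C)(C)C(C)(C)C
F7 | step 10 | (2R,3S)-2-Ar-3-[(tert-butyldimethylsilyloxy)methyl]-7-methoxy-2,3-dihydrobenzofuran-5-carbaldehyde | COc1cc([C@@H]2Oc3c(OC)cc(C=O)cc3[C@H]2CO[Si](C)(C)C(C)(C)C)cc(OC)c1O[Si](C)(C)C(C)(C)C
F8 | step 10 | ethyl (E)-3-{(2R,3S)-2-Ar-3-[(tert-butyldimethylsilyloxy)methyl]-7-methoxy-2,3-dihydrobenzofuran-5-yl}prop-2-enoate | COc1cc([C@@H]2Oc3c(OC)cc(/C=C/C(=O)OCC)cc3[C@H]2CO[Si](C)(C)C(C)(C)C)cc(OC)c1O[Si](C)(C)C(C)(C)C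
F9 | step 10 | (E)-3-{(2R,3S)-2-Ar-3-[(tert-butyldimethylsilyloxy)methyl]-7-methoxy-2,3-dihydrobenzofuran-5-yl}prop-2-en-1-ol | COc1cc([C@@H]2Oc3c(OC)cc(/C=C/CO)cc3[C@H]2CO[Si](C)(C)C(C)(C)C)cc(OC)c1O[Si](C)(C)C(C)(C)C
F10 | step 12 | (2R,3S)-2-Ar-3-[(tert-butyldimethylsilyloxy)methyl]-5-[(E)-3-(tert-butyldimethylsilyloxy)prop-1-enyl]-7-methoxy-4-(trimethylstannyl)-2,3-dihydrobenzofuran | COc1cc([C@@H]2Oc3c(OC)cc(/C=C/CO[Si](C)(C)C(C)(C)C)c([Sn](C)(C)C)c3[C@H]2CO[Si](C)(C)C(C)(C)C)cc(OC)c1O[Si](C)(C)C(C)(C)C
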